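**Retrosynthetic overview**

1. The strategy rests on one feature of the target. C3 (ketone) and C8 (acyloxy carbinol) lie 1,6 to each other across the ten-membered ring and C4=C5 is ring-cis, so the carbocycle is a decalin with its C3–C8 bond cut. Ring A is C3–C4–C5–C6–C7–C8 and ring B is C3–C2–C1–C10–C9–C8.
2. Target 35 ⇐ C15 desilylation, oxidative lactonisation of the C6/C12 diol, C8 acylation and C10-hydroxyl-directed C8 reduction ⇐ hydroxy dienone 27 ⇐ epoxy dione 24, whose C1–C10 epoxide is opened at C1 by selenolate and eliminated to the E C1=C2 enone.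
3. Key disconnection: 24 ⇐ cis-fused decalin 3,8-diol 23 by Pb(OAc)4 scission of the C3–C8 glycol.
4. 23 ⇐ ring B by ring-closing metathesis of a C3 allyl and a C8 methallyl group, then epoxidation syn to the hydroxyls and C15 oxidation. The C3 and C6 oxygens come from one singlet-oxygen [4+2] addition to a C3-allyl cyclohexa-1,3-diene, on the face of C8–OH.
5. The diene comes from (S)-carvone (ring A, C7) by C12 oxygenation, C8 methallylation then hydroxylation, dienyl triflate formation and allyl coupling. Ring order: ring A (carvone), ring B (step 11), ten-membered ring (step 15), lactone (step 20).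

Key step: step 15

Remark: locants C1–C15 are the germacrane locants of the target (C12 lactone carbonyl, C13 exo-methylene carbon, C14 the methyl on C10, C15 the hydroxymethyl carbon); "upper face" is the face of ring A opposite to the C7 side chain.

**Route**

Step 1
Reactants: 1 (S)-carvone
Product: 2 (5S)-5-(3-chloroprop-1-en-2-yl)-2-methylcyclohex-2-en-1-one
Conditions: Ca(OCl)2, CO2 (dry ice), CH2Cl2/H2O, 0 °C
Reagents that add atoms: calcium hypochlorite, [Ca+2].[O-]Cl.[O-]Cl
Why: Ene-type allylic chlorination by hypochlorous acid should attack only the electron-rich 1,1-disubstituted isopropenyl alkene (the enone alkene is deactivated) and place chlorine on C12 without touching C7.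

Step 2
Reactants: 2 C12 chloride
Product: 4 (5S)-5-(3-hydroxyprop-1-en-2-yl)-2-methylcyclohex-2-en-1-one, via allylic acetate 3 (not isolated)
Conditions: KOAc, Bu4NI (cat.), DMF, 60 °C; then K2CO3 (cat.), MeOH, 0 °C to rt
Reagents that add atoms: potassium acetate, CC(=O)[O-].[K+]
Why: SN2 displacement of the primary allylic chloride by acetate followed by base-catalysed transesterification with methanol should unmask the C12 alcohol while the enone stays intact.

Step 3
Reactants: 4 C12 alcohol
Product: 5 C12 tert-butyldimethylsilyl ether of 4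
Conditions: TBSCl, imidazole, DMF, rt
Reagents that add atoms: tert-butyldimethylsilyl chloride, CC(C)(C)[Si](C)(C)Cl
Why: Imidazole-promoted silylation of the primary allylic alcohol gives an ether that should survive the enolate, coupling and oxidation steps that follow.

Step 4
Reactants: 5 silyl ether; 6 3-bromo-2-methylpropene
Product: 8 8-methallyl enone (mixture of C8 epimers), via lithium enolate 7 (not isolated)
Conditions: LiN(i-Pr)2, THF, −78 °C; then 6, DMPU, −78 to −20 °C
Reagents that add atoms: 3-bromo-2-methylpropene (6), C=C(C)CBr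
Why: Kinetic deprotonation of the enone at the alpha-prime carbon C8 gives the cross-conjugated enolate, whose SN2 alkylation by the allylic bromide brings in C9, C10 and C14; the C8 configuration is irrelevant because C8 is enolised again in step 5.

Step 5
Reactants: 8 8-methallyl enone
Product: 10 8-hydroxy-8-methallyl enone (C8–OH trans to the C7 side chain), via potassium enolate 9 (not isolated)
Conditions: KN(SiMe3)2, THF, −78 °C; then 2-(phenylsulfonyl)-3-phenyloxaziridine, −78 °C
Reagents that add atoms: 2-(phenylsulfonyl)-3-phenyloxaziridine, O=S(=O)(N1OC1c1ccccc1)c1ccccc1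
Why: Enolate hydroxylation by the sulfonyloxaziridine should occur on the face of the tetrasubstituted enolate opposite to the adjacent C7 side chain, so alkylating first and hydroxylating second puts C8–OH trans to that chain and the methallyl group cis to it.

Step 6
Reactants: 10 8-hydroxy enone
Product: 11 C8 trimethylsilyl ether of 10
Conditions: TMSCl, imidazole, DMF, rt
Reagents that add atoms: trimethylsilyl chloride, C[Si](C)(C)Cl
Why: Silylation of the tertiary α-ketol hydroxyl removes the acidic proton that would otherwise consume base and compete for the triflating agent in step 7.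

Step 7
Reactants: 11 silyl ether
Product: 13 dienyl triflate (C3–OTf, C3=C4 and C5=C6), via potassium dienolate 12 (not isolated)
Conditions: KN(SiMe3)2, THF, −78 to −40 °C; then PhNTf2, −78 to 0 °C
Reagents that add atoms: N-phenylbis(trifluoromethanesulfonimide), O=S(=O)(N(c1ccccc1)S(=O)(=O)C(F)(F)F)C(F)(F)F
Why: With C8 quaternary the only acidic position is the gamma carbon C6, so deprotonation gives the extended dienolate and O-sulfonylation (enol triflate formation) fixes the C3=C4–C5=C6 diene with a leaving group on C3.

Step 8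
Reactants: 13 dienyl triflate; 14 allyltributylstannane
Product: 16 3-allyl dienol (free C8–OH), via silyl ether triene 15 (not isolated)
Conditions: 14, Pd(PPh3)4 (5 mol %), LiCl, THF, 65 °C; then K2CO3, MeOH, rt
Reagents that add atoms: allyltributylstannane (14), C=CC[Sn](CCCC)(CCCC)CCCC
Why: Stille coupling (oxidative addition of zerovalent palladium to the dienyl triflate, chloride-assisted transmetalation from tin, reductive elimination) attaches C2 and C1 to the trigonal C3 without creating a stereocentre, and carbonate methanolysis of the trimethylsilyl ether then frees C8–OH.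

Step 9
Reactants: 16 3-allyl dienol
Product: 18 3,6,8-triol (three hydroxyls on the upper face; C7 chain, allyl and methallyl on the lower face), via endoperoxide 17 (not isolated)
Conditions: O2, visible light, tetraphenylporphyrin (cat.), CH2Cl2, −78 °C; then thiourea, MeOH, −78 °C to rt
Reagents that add atoms: dioxygen, O=O
Why: [4+2] cycloaddition of singlet oxygen to the cyclohexa-1,3-diene followed by reduction of the O–O bond should deliver both oxygens to the diene face that carries C8–OH (hydrogen-bond guidance, and the other face is blocked by the C7 chain and the C8 methallyl group), so C3–OH forms cis to C8–OH with the allyl group cis to the methallyl group, and C6–OH forms trans to the C7 chain.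

Step 10
Reactants: 18 triol
Product: 19 6-O-triethylsilyl ether of 18
Conditions: TESCl, imidazole, CH2Cl2, 0 °C
Reagents that add atoms: triethylsilyl chloride, CC[Si](Cl)(CC)CC
Why: Silylation should be selective for the only secondary alcohol (C6–OH), since the two tertiary hydroxyls at C3 and C8 do not react with a silyl chloride under these conditions.

Step 11
Reactants: 19 diene diol
Product: 20 cis-fused decalin 3,8-diol with C1=C10
Conditions: second-generation Grubbs catalyst RuCl2(=CHPh)(PCy3)(H2IMes) (5 mol %), CH2Cl2, 40 °C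
Reagents that add atoms: none
Why: Ring-closing metathesis between the allyl group on C3 and the methallyl group on C8, which sit cis on vicinal carbons, should close ring B as a trisubstituted cyclohexene with loss of ethylene, while the hindered C11=C13 and the ring alkene C4=C5 stay out of the reaction.

Step 12
Reactants: 20 decalin alkene
Product: 21 1,10-epoxide of 20 (epoxide oxygen syn to both ring-fusion hydroxyls)
Conditions: mCPBA, NaHCO3, CH2Cl2, 0 °C
Reagents that add atoms: 3-chloroperbenzoic acid, OOC(=O)c1cccc(Cl)c1
Why: Peracid (Prilezhaev) epoxidation should select the electron-rich trisubstituted C1=C10 over the oxygen-flanked C4=C5 and the 1,1-disubstituted C11=C13, and should attack the convex face of the cis-decalin under hydrogen-bond guidance from the two homoallylic ring-fusion hydroxyls, which sets C1 and the C10 carbinol configuration of the target.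

Step 13
Reactants: 21 epoxy diol
Product: 22 15-hydroxy derivative of 21
Conditions: SeO2 (0.5 equiv), t-BuOOH, CH2Cl2, rt
Reagents that add atoms: selenium dioxide, O=[Se]=O; tert-butyl hydroperoxide, CC(C)(C)OO
Why: Riley allylic oxidation (ene reaction then [2,3]-shift) should hydroxylate C15, the only hydrogen-bearing allylic carbon on the more substituted end of the one remaining trisubstituted alkene, a reagent known to spare trisubstituted epoxides and to react more slowly with 1,1-disubstituted alkenes such as C11=C13.

Step 14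
Reactants: 22 allylic alcohol
Product: 23 15-O-triisopropylsilyl ether of 22 (scission precursor)
Conditions: TIPSCl, imidazole, DMF, 0 °C to rt
Reagents that add atoms: triisopropylsilyl chloride, CC(C)[Si](Cl)(C(C)C)C(C)C
Why: The bulky silyl chloride should react only with the primary allylic hydroxyl, leaving the ring-fusion glycol free for the scission.

Step 15
Reactants: 23 cis-fused decalin 3,8-diol
Product: 24 ten-membered (4Z)-1,10-epoxy-3,8-dione
Conditions: Pb(OAc)4, NaHCO3 (solid), CH2Cl2, −20 °C
Reagents that add atoms: none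
Why: The two cis tertiary hydroxyls exchange acetate on tetravalent lead to give a five-membered cyclic lead diester, which fragments in a two-electron process that breaks the C3–C8 bond and releases divalent lead and the C3 and C8 ketones. The closest known reaction type is the Criegee glycol cleavage of cis-9,10-dihydroxydecalins to cyclodecane-1,6-diones. No ring is closed by bond formation: the ten-membered ring appears because the bond shared by ring A and ring B is cut, so there is no entropically costly macrocyclisation and C4=C5 keeps the ring-cis (Z) geometry inherited from ring A. No stereocentre is created; C3 and C8 become trigonal, and C6, C7, C1 and C10 are not touched. The step needs chemoselectivity for the glycol over the epoxide, three silyl ethers and two alkenes, secured by the specificity of Pb(OAc)4 for 1,2-diols and by the cis-diol geometry from step 9, which allows fast cyclic ester formation at low temperature. It also needs the 1,6-dione with its β,γ-unsaturated C8 ketone to survive, which is addressed by the aprotic bicarbonate-buffered medium, the low temperature and immediate use in step 16.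

Step 16
Reactants: 24 epoxy dione
Product: 27 10-hydroxy-(1E,4Z)-1,4-diene-3,8-dione, via hydroxy selenide 25 (not isolated), via selenoxide 26 (not isolated)
Conditions: PhSeH, i-Pr2NEt, EtOH/THF, 0 °C to rt; then 30% H2O2, pyridine, 0 °C to rt
Reagents that add atoms: none
Why: The weakly basic selenolate should open the epoxide by SN2 attack at the less substituted C1 and leave the C10–O bond and configuration intact, and the selenoxide formed on oxidation can undergo syn-elimination only towards C2 (C10 bears no hydrogen), which should give the conjugated E C1=C2 enone and the tertiary C10 alcohol with defined regiochemistry.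

Step 17
Reactants: 27 hydroxy dienone
Product: 28 8,10-anti-diol
Conditions: Me4NBH(OAc)3, MeCN/AcOH, −30 °C
Reagents that add atoms: none
Why: In the Evans–Saksena reduction the C10 hydroxyl exchanges onto boron and hydride is delivered intramolecularly through a six-membered chair transition state to the β-ketone C8, which should give the 1,3-anti diol required at C8, while the cross-conjugated C3 ketone, which has no β-hydroxyl, is not reduced.

Step 18
Reactants: 28 diol; 29 (R)-2-methylbutanoic acid
Product: 30 8-O-[(R)-2-methylbutanoyl] ester of 28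
Conditions: 29, DCC, DMAP (cat.), CH2Cl2, 0 °C to rt
Reagents that add atoms: (R)-2-methylbutanoic acid (29), CC[C@@H](C)C(=O)O
Why: Steglich esterification should acylate the secondary C8 hydroxyl only (the tertiary C10 hydroxyl is inert), and carbodiimide activation at low temperature is expected to preserve the α-stereocentre of the acid.

Step 19
Reactants: 30 ester
Product: 31 6,12-diol (15-O-triisopropylsilyl retained)
Conditions: HF·pyridine, pyridine, THF, 0 °C
Reagents that add atoms: none
Why: Buffered fluoride desilylation should cleave the secondary triethylsilyl and the primary tert-butyldimethylsilyl ethers much faster than the primary triisopropylsilyl ether.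

Step 20
Reactants: 31 diol
Product: 34 15-O-triisopropylsilyl lactone, via hydroxy enal 32 (not isolated), via lactol 33 (not isolated)
Conditions: TEMPO (cat.), PhI(OAc)2, CH2Cl2, rt
Reagents that add atoms: none
Why: Oxoammonium (TEMPO) oxidation should select the primary allylic C12 alcohol over the secondary C6 alcohol, the enal is trapped by C6–OH as the lactol, and a second oxidation gives the α-methylene γ-lactone without touching C6 or C7.

Step 21
Reactants: 34 silyl ether
Product: 35 target compound CNP0232405.1
Conditions: HF·pyridine, THF, rt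
Reagents that add atoms: none
Why: Acidic fluoride desilylation of the primary allylic triisopropylsilyl ether avoids the basic conditions that would endanger the α-methylene lactone and the dienone, and releases the C15 alcohol.

**Compound list**

1 | (S)-carvone, (5S)-2-methyl-5-(prop-1-en-2-yl)cyclohex-2-en-1-one | CC1=CC[C@@H](CC1=O)C(C)=C | starting material
2 | (5S)-5-(3-chloroprop-1-en-2-yl)-2-methylcyclohex-2-en-1-one (C12 chloride) | CC1=CC[C@@H](CC1=O)C(=C)CCl | intermediate
3 | (5S)-5-(3-acetoxyprop-1-en-2-yl)-2-methylcyclohex-2-en-1-one (C12 acetate) | CC1=CC[C@@H](CC1=O)C(=C)COC(C)=O | intermediate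
4 | (5S)-5-(3-hydroxyprop-1-en-2-yl)-2-methylcyclohex-2-en-1-one (C12 alcohol) | CC1=CC[C@@H](CC1=O)C(=C)CO | intermediate
5 | C12 tert-butyldimethylsilyl ether of 4 | CC1=CC[C@@H](CC1=O)C(=C)CO[Si](C)(C)C(C)(C)C | intermediate
6 | 3-bromo-2-methylpropene | C=C(C)CBr | starting material
7 | lithium enolate of 5 (C3–OLi, C3=C8, C4=C5) | CC1=CC[C@@H](C=C1O[Li])C(=C)CO[Si](C)(C)C(C)(C)C | intermediate
8 | 8-methallyl enone, mixture of C8 epimers, C7 as in 1 | CC1=CC[C@@H](C(CC(C)=C)C1=O)C(=C)CO[Si](C)(C)C(C)(C)C | intermediate
9 | potassium enolate of 8 (C3–OK, C3=C8) | CC1=CC[C@@H](C(CC(C)=C)=C1O[K])C(=C)CO[Si](C)(C)C(C)(C)C | intermediate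
10 | 8-hydroxy-8-methallyl enone, C8–OH trans to the C7 side chain | CC1=CC[C@@H]([C@](O)(CC(C)=C)C1=O)C(=C)CO[Si](C)(C)C(C)(C)C | intermediate
11 | C8 trimethylsilyl ether of 10 | CC1=CC[C@@H]([C@](O[Si](C)(C)C)(CC(C)=C)C1=O)C(=C)CO[Si](C)(C)C(C)(C)C | intermediate
12 | potassium dienolate of 11 (C3–OK, C3=C4, C5=C6) | CC1=C(O[K])[C@@](O[Si](C)(C)C)(CC(C)=C)[C@H](C=C1)C(=C)CO[Si](C)(C)C(C)(C)C | intermediate
13 | dienyl triflate (C3–OTf, C3=C4, C5=C6), C7 and C8 as in 11 | CC1=C(OS(=O)(=O)C(F)(F)F)[C@@](O[Si](C)(C)C)(CC(C)=C)[C@H](C=C1)C(=C)CO[Si](C)(C)C(C)(C)C | intermediate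
14 | allyltributylstannane | C=CC[Sn](CCCC)(CCCC)CCCC | starting material
15 | 3-allyl cyclohexa-1,3-diene, C8 trimethylsilyl ether | CC1=C(CC=C)[C@@](O[Si](C)(C)C)(CC(C)=C)[C@H](C=C1)C(=C)CO[Si](C)(C)C(C)(C)C | intermediate
16 | 3-allyl cyclohexa-1,3-diene with free C8–OH (dienol) | CC1=C(CC=C)[C@@](O)(CC(C)=C)[C@H](C=C1)C(=C)CO[Si](C)(C)C(C)(C)C | intermediate
17 | 3,6-endoperoxide (2,3-dioxabicyclo[2.2.2]oct-5-ene), peroxide bridge on the face of C8–OH | CC1=C[C@H]2OO[C@]1(CC=C)[C@@](O)(CC(C)=C)[C@H]2C(=C)CO[Si](C)(C)C(C)(C)C | intermediate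
18 | 3,6,8-triol, hydroxyls on the upper face; C7 chain, C3 allyl and C8 methallyl on the lower face | CC1=C[C@@H](O)[C@H](C(=C)CO[Si](C)(C)C(C)(C)C)[C@](O)(CC(C)=C)[C@]1(O)CC=C | intermediate
19 | 6-O-triethylsilyl ether of 18 | CC1=C[C@@H](O[Si](CC)(CC)CC)[C@H](C(=C)CO[Si](C)(C)C(C)(C)C)[C@](O)(CC(C)=C)[C@]1(O)CC=C | intermediate
20 | cis-fused decalin 3,8-diol with C1=C10 and C4=C5 | CC1=C[C@@H](O[Si](CC)(CC)CC)[C@H](C(=C)CO[Si](C)(C)C(C)(C)C)[C@]2(O)CC(C)=CC[C@]12O | intermediate
21 | 1,10-epoxide of 20, epoxide oxygen syn to both hydroxyls | CC1=C[C@@H](O[Si](CC)(CC)CC)[C@H](C(=C)CO[Si](C)(C)C(C)(C)C)[C@]2(O)C[C@@]3(C)O[C@H]3C[C@]12O | intermediate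
22 | 15-hydroxy derivative of 21 | OCC1=C[C@@H](O[Si](CC)(CC)CC)[C@H](C(=C)CO[Si](C)(C)C(C)(C)C)[C@]2(O)C[C@@]3(C)O[C@H]3C[C@]12O | intermediate
23 | 15-O-triisopropylsilyl ether of 22, decalin 3,8-diol with 1,10-epoxide (scission precursor) | CC(C)[Si](OCC1=C[C@@H](O[Si](CC)(CC)CC)[C@H](C(=C)CO[Si](C)(C)C(C)(C)C)[C@]2(O)C[C@@]3(C)O[C@H]3C[C@]12O)(C(C)C)C(C)C | intermediate
24 | ten-membered (4Z)-1,10-epoxy-3,8-dione (scission product) | CC[Si](CC)(CC)O[C@@H]1/C=C(/CO[Si](C(C)C)(C(C)C)C(C)C)C(=O)C[C@@H]2O[C@]2(C)CC(=O)[C@H]1C(=C)CO[Si](C)(C)C(C)(C)C | intermediate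
25 | 1-phenylseleno-10-hydroxy-3,8-dione (C1 inverted, C10 retained) | CC[Si](CC)(CC)O[C@@H]1/C=C(/CO[Si](C(C)C)(C(C)C)C(C)C)C(=O)C[C@@H]([Se]c2ccccc2)[C@](C)(O)CC(=O)[C@H]1C(=C)CO[Si](C)(C)C(C)(C)C | intermediate
26 | selenoxide of 25 | CC[Si](CC)(CC)O[C@@H]1/C=C(/CO[Si](C(C)C)(C(C)C)C(C)C)C(=O)C[C@@H]([Se](=O)c2ccccc2)[C@](C)(O)CC(=O)[C@H]1C(=C)CO[Si](C)(C)C(C)(C)C | intermediate
27 | 10-hydroxy-(1E,4Z)-1,4-diene-3,8-dione | CC[Si](CC)(CC)O[C@@H]1/C=C(/CO[Si](C(C)C)(C(C)C)C(C)C)C(=O)/C=C/[C@](C)(O)CC(=O)[C@H]1C(=C)CO[Si](C)(C)C(C)(C)C | intermediate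
28 | 8,10-anti-diol (C8 alcohol) | CC[Si](CC)(CC)O[C@@H]1/C=C(/CO[Si](C(C)C)(C(C)C)C(C)C)C(=O)/C=C/[C@](C)(O)C[C@@H](O)[C@H]1C(=C)CO[Si](C)(C)C(C)(C)C | intermediate
29 | (R)-2-methylbutanoic acid | CC[C@@H](C)C(=O)O | starting material
30 | 8-O-[(R)-2-methylbutanoyl] ester of 28 | CC[Si](CC)(CC)O[C@@H]1/C=C(/CO[Si](C(C)C)(C(C)C)C(C)C)C(=O)/C=C/[C@](C)(O)C[C@@H](OC(=O)[C@H](C)CC)[C@H]1C(=C)CO[Si](C)(C)C(C)(C)C | intermediate
31 | 6,12-diol, 15-O-triisopropylsilyl retained | O[C@@H]1/C=C(/CO[Si](C(C)C)(C(C)C)C(C)C)C(=O)/C=C/[C@](C)(O)C[C@@H](OC(=O)[C@H](C)CC)[C@H]1C(=C)CO | intermediate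
32 | 6-hydroxy-12-al (hydroxy enal) | O[C@@H]1/C=C(/CO[Si](C(C)C)(C(C)C)C(C)C)C(=O)/C=C/[C@](C)(O)C[C@@H](OC(=O)[C@H](C)CC)[C@H]1C(=C)C=O | intermediate
33 | 12,6-lactol | C=C1C(O)O[C@@H]2/C=C(/CO[Si](C(C)C)(C(C)C)C(C)C)C(=O)/C=C/[C@](C)(O)C[C@@H](OC(=O)[C@H](C)CC)[C@@H]12 | intermediate
34 | 15-O-triisopropylsilyl ether of the target lactone | C=C1C(=O)O[C@@H]2/C=C(/CO[Si](C(C)C)(C(C)C)C(C)C)C(=O)/C=C/[C@](C)(O)C[C@@H](OC(=O)[C@H](C)CC)[C@@H]12 | intermediate
35 | CNP0232405.1 | C=C1C(=O)O[C@@H]2/C=C(/CO)C(=O)/C=C/[C@](C)(O)C[C@@H](OC(=O)[C@H](C)CC)[C@@H]12 | target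

**Step count and risks**

Total step count: 21. Longest linear sequence: 21 steps, from (S)-carvone (1) to 35.

The three steps most likely to fail:

Step 15 (glycol scission). The 3,8-dione may react on in the flask as it forms: acetolysis or transannular opening of the trisubstituted epoxide promoted by the lead salts and acetic acid, transannular aldol closure between an enol at C2 or C9 and the opposite carbonyl, or migration of C11=C13 into conjugation with the C8 ketone. The fallback keeps the same scission but takes the epoxide out of its substrate. It sets out from 20. Dihydroxylation of C1=C10 from the convex face (OsO4 cat., NMO, acetone/water) should give the 1,3,8,10-tetraol F1. Ac2O/pyridine acetylates only the secondary C1 hydroxyl to give the C1 acetate F2. SeO2/t-BuOOH as in step 13 gives the 15-alcohol F3, and TIPSCl/imidazole gives the silyl ether F4. Pb(OAc)4 scission then gives the 1-acetoxy-10-hydroxy-3,8-dione F5. In F5 the only β-leaving group is on C1, so brief treatment with Et3N in CH2Cl2 (E1cB loss of acetic acid) should give the E enone and return to the route at 27. The C10 configuration is the same because osmium and the peracid attack the same face.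

Step 16 (epoxide opening and elimination). The selenolate may add reversibly to the dienone, the SN2 opening at C1 may be slow in the medium ring, or the syn-elimination may give some of the Z enone. The fallback changes the mechanism from nucleophilic opening to base-induced isomerisation. It sets out from 24. Et3N in CH2Cl2 at rt deprotonates C2 and the enolate opens the C1–O bond by E1cB, giving 27 in one operation, where it rejoins the route. This adds no new compound (F0). Its own risk is competing enolisation at C9, which is why it is not the first choice.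

Step 17 (directed reduction). Facial selectivity of the internal hydride delivery may be poor, because the tertiary C10 carbinol offers two substituents of similar size (the methyl group and C1) to the chair transition state inside a ten-membered ring. The fallback replaces internal delivery by chelation-controlled external delivery followed by inversion. It sets out from 27. Narasaka–Prasad reduction (Et2BOMe, NaBH4, THF/MeOH, −78 °C) through the boron chelate should give the 8,10-syn-diol F6. Mitsunobu esterification of F6 with acid 29 (PPh3, DIAD, THF, 0 °C) inverts C8 while installing the ester, and returns to the route at 30.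

**Further compounds**

F1 | step 15 | 1,3,8,10-tetraol (C1 and C10 hydroxyls syn to the ring-fusion hydroxyls) | CC1=C[C@@H](O[Si](CC)(CC)CC)[C@H](C(=C)CO[Si](C)(C)C(C)(C)C)[C@]2(O)C[C@@](C)(O)[C@@H](O)C[C@]12O
F2 | step 15 | C1 acetate of F1 | CC1=C[C@@H](O[Si](CC)(CC)CC)[C@H](C(=C)CO[Si](C)(C)C(C)(C)C)[C@]2(O)C[C@@](C)(O)[C@@H](OC(C)=O)C[C@]12O
F3 | step 15 | 15-hydroxy derivative of F2 | OCC1=C[C@@H](O[Si](CC)(CC)CC)[C@H](C(=C)CO[Si](C)(C)C(C)(C)C)[C@]2(O)C[C@@](C)(O)[C@@H](OC(C)=O)C[C@]12O
F4 | step 15 | 15-O-triisopropylsilyl ether of F3 | CC(C)[Si](OCC1=C[C@@H](O[Si](CC)(CC)CC)[C@H](C(=C)CO[Si](C)(C)C(C)(C)C)[C@]2(O)C[C@@](C)(O)[C@@H](OC(C)=O)C[C@]12O)(C(C)C)C(C)C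
F5 | step 15 | ten-membered 1-acetoxy-10-hydroxy-3,8-dione | CC[Si](CC)(CC)O[C@@H]1/C=C(/CO[Si](C(C)C)(C(C)C)C(C)C)C(=O)C[C@H](OC(C)=O)[C@](C)(O)CC(=O)[C@H]1C(=C)CO[Si](C)(C)C(C)(C)C
F0 | step 16 | none | none
F6 | step 17 | 8,10-syn-diol (C8 epimer of 28) | CC[Si](CC)(CC)O[C@@H]1/C=C(/CO[Si](C(C)C)(C(C)C)C(C)C)C(=O)/C=C/[C@](C)(O)C[C@H](O)[C@H]1C(=C)CO[Si](C)(C)C(C)(C)C
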